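## Retrosynthetic overview

1. The last bond made is C-7/C-8 of the side chain: catalytic asymmetric addition of a terminal diynone to (Z)-dec-2-enal, which sets the 8S carbinol.
2. The terminal diynone comes by desilylation of the Michael adduct of ferulenol (3-farnesyl-4-hydroxycoumarin) and a silyl-capped vinyl diynyl ketone. This organocatalytic Michael addition forms the bond from ring carbon C-3 to the side-chain CH2 and sets the quaternary 3S centre, the first stereocentre of the route.
3. Ferulenol comes from 4-hydroxycoumarin and farnesyl acetate (C-allylation), the vinyl diynyl ketone from bis(trimethylsilyl)butadiyne and 3-chloropropanoyl chloride, and the enal from dec-2-yn-1-ol.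
4. Rings: none is built. The benzopyranone bicycle is bought as 4-hydroxycoumarin and is only dearomatised to the chromane-2,4-dione in the Michael step.

Assumption: the facial sense of the two catalyst-controlled steps is assigned by model only. Cat-Q is taken to deliver the enone to the Re face of ring carbon C-3 (giving 3S) and (S,S)-ProPhenol to deliver the alkynyl group to the Re face of the enal (giving 8S); if either proves opposite, the quinidine-derived pseudo-enantiomer of Cat-Q or (R,R)-ProPhenol is used instead.

Catalysts: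
- Cat-Q = quinine-derived squaramide, 3-{[3,5-bis(trifluoromethyl)phenyl]amino}-4-{[(8α,9S)-6′-methoxycinchonan-9-yl]amino}cyclobut-3-ene-1,2-dione.
- (S,S)-ProPhenol = 2,6-bis{[(2S)-2-(hydroxydiphenylmethyl)pyrrolidin-1-yl]methyl}-4-methylphenol.

## Route

Step 1
Reactants: 1 4-hydroxycoumarin; 2 (2E,6E)-farnesyl acetate
Product: 3 ferulenol (4-hydroxy-3-[(2E,6E)-3,7,11-trimethyldodeca-2,6,10-trien-1-yl]-2H-chromen-2-one)
Conditions: Pd(PPh3)4 (5 mol %), 1 (1.5 equiv), THF, 40 °C
Reagents that add atoms: none
Why: Tsuji–Trost allylation, in which zerovalent palladium ionises the allylic acetate, the departing acetate deprotonates the acidic coumarin, and the soft C-3 nucleophile attacks the unsubstituted terminus of the π-farnesyl complex (any O-allyl ether is re-ionised), giving the linear (2E) C-farnesyl product; no stereocentre is formed.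

Step 2
Reactants: 4 1,4-bis(trimethylsilyl)buta-1,3-diyne; 5 3-chloropropanoyl chloride
Product: 7 enone 7-(trimethylsilyl)hept-1-ene-4,6-diyn-3-one, via chloroketone 6 (not isolated)
Conditions: AlCl3 (1.1 equiv), CH2Cl2, −20 to 0 °C; cold dilute HCl wash; then Et3N (1.2 equiv), CH2Cl2, −20 °C, 15 min
Reagents that add atoms: none
Why: Friedel–Crafts-type ipso-acylation of an alkynylsilane (attack at the silicon-bearing carbon, then loss of Me3SiCl) stops after one acylation because the acyl diyne is deactivated, and the β-chloro ketone then undergoes E1cB elimination with Et3N to unveil the vinyl ketone; no stereocentre is formed.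

Step 3
Reactants: 3 ferulenol; 7 7-(trimethylsilyl)hept-1-ene-4,6-diyn-3-one
Product: 8 (3S)-3-[3-oxo-7-(trimethylsilyl)hepta-4,6-diyn-1-yl]-3-[(2E,6E)-3,7,11-trimethyldodeca-2,6,10-trien-1-yl]chromane-2,4-dione
Conditions: Cat-Q (10 mol %), 7 (1.3 equiv, slow addition), toluene, −30 °C, 48 h
Reagents that add atoms: none
Why: Proposed new method: the quinuclidine nitrogen deprotonates the acidic 3-alkyl-4-hydroxycoumarin (pKa about 5) to a tight chiral ammonium coumarinolate while the squaramide N–H pair binds and activates the ketone of 7, so the C–C bond forms at the unhindered vinyl CH2 terminus (the ynone β-carbon is internal, the far diyne end is blocked by SiMe3, and O-adducts at the vinyl group revert) and the catalyst pocket tells the benzo-fused C-4 side from the lactone C-2 side, leading the enone to the Re face of C-3 and setting the all-carbon quaternary centre as S; the closest known reaction type is the bifunctional cinchona squaramide- or thiourea-catalysed Michael addition of α-substituted cyclic β-keto esters and 2-substituted 1,3-diketones to vinyl ketones, which has not been shown for 3-alkyl-4-hydroxycoumarins or for a cross-conjugated vinyl diynyl ketone.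

Step 4
Reactants: 8 the silyl-capped Michael adduct
Product: 9 (3S)-3-(3-oxohepta-4,6-diyn-1-yl)-3-[(2E,6E)-3,7,11-trimethyldodeca-2,6,10-trien-1-yl]chromane-2,4-dione
Conditions: Bu4NF (1.05 equiv), AcOH (1.5 equiv), THF, −78 °C, 15 min; used at once
Reagents that add atoms: none
Why: Fluoride-induced protodesilylation of the alkynyl C–Si bond is very fast for an acyl-conjugated diynylsilane, the AcOH buffer keeps free base away from the aryl lactone and the ynone, and the quaternary C-3 has no α-hydrogen and cannot epimerise.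

Step 5
Reactants: 10 dec-2-yn-1-ol
Product: 11 (2Z)-dec-2-en-1-ol
Conditions: H2 (1 atm), Pd/CaCO3 poisoned with Pb(OAc)2, quinoline, hexane, 20 °C
Reagents that add atoms: none
Why: Lindlar semi-hydrogenation delivers H2 syn on the poisoned palladium surface and stops at the alkene, giving the (Z)-olefin.

Step 6
Reactants: 11 (2Z)-dec-2-en-1-ol
Product: 12 (2Z)-dec-2-enal
Conditions: PhI(OAc)2 (1.1 equiv), TEMPO (10 mol %), CH2Cl2, 0 to 20 °C; used fresh
Reagents that add atoms: none
Why: TEMPO/PhI(OAc)2 oxidation (oxoammonium mechanism) of the allylic alcohol is base-free and stops at the aldehyde, so the (Z)-geometry is kept.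

Step 7
Reactants: 9 the terminal diynone; 12 (2Z)-dec-2-enal
Product: 14 (3S)-3-[(8S,9Z)-8-hydroxy-3-oxoheptadec-9-ene-4,6-diyn-1-yl]-3-[(2E,6E)-3,7,11-trimethyldodeca-2,6,10-trien-1-yl]chromane-2,4-dione (CNP0346147.1), via alkynylzinc 13 (not isolated)
Conditions: (S,S)-ProPhenol (20 mol %), Me2Zn (2.0 equiv), Ph3PO (40 mol %), toluene, 20 °C, 1 h; then 12 (1.5 equiv), 0–4 °C, 24 h; aq. NH4Cl
Reagents that add atoms: none
Why: Trost asymmetric alkynylation, in which the dinuclear zinc complex assembled in the flask from Me2Zn and (S,S)-ProPhenol binds both the alkynylzinc and the aldehyde and delivers the alkynyl group to the Re face of the enal under catalyst control (the remote C-3 centre has no influence), setting C-8 as S, while the hindered aryl ketone, the lactone and the ynone are inert to the organozinc at 0–4 °C; 1,3-diynes and α,β-unsaturated aldehydes are established partners for this reaction.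

## Compound list

1 | 4-hydroxycoumarin (4-hydroxy-2H-chromen-2-one) | O=c1cc(O)c2ccccc2o1 | starting material
2 | (2E,6E)-farnesyl acetate ((2E,6E)-3,7,11-trimethyldodeca-2,6,10-trien-1-yl acetate) | CC(=O)OC/C=C(\C)CC/C=C(\C)CCC=C(C)C | starting material
3 | ferulenol, 4-hydroxy-3-[(2E,6E)-3,7,11-trimethyldodeca-2,6,10-trien-1-yl]-2H-chromen-2-one | O=c1oc2ccccc2c(O)c1C/C=C(\C)CC/C=C(\C)CCC=C(C)C | intermediate
4 | 1,4-bis(trimethylsilyl)buta-1,3-diyne | C[Si](C)(C)C#CC#C[Si](C)(C)C | starting material
5 | 3-chloropropanoyl chloride | O=C(Cl)CCCl | starting material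
6 | 1-chloro-7-(trimethylsilyl)hepta-4,6-diyn-3-one (chloroketone, formed in the flask, not isolated) | ClCCC(=O)C#CC#C[Si](C)(C)C | intermediate
7 | 7-(trimethylsilyl)hept-1-ene-4,6-diyn-3-one | C=CC(=O)C#CC#C[Si](C)(C)C | intermediate
8 | (3S)-3-[3-oxo-7-(trimethylsilyl)hepta-4,6-diyn-1-yl]-3-[(2E,6E)-3,7,11-trimethyldodeca-2,6,10-trien-1-yl]chromane-2,4-dione | C[Si](C)(C)C#CC#CC(=O)CC[C@@]1(C/C=C(\C)CC/C=C(\C)CCC=C(C)C)C(=O)Oc2ccccc2C1=O | intermediate
9 | (3S)-3-(3-oxohepta-4,6-diyn-1-yl)-3-[(2E,6E)-3,7,11-trimethyldodeca-2,6,10-trien-1-yl]chromane-2,4-dione | C#CC#CC(=O)CC[C@@]1(C/C=C(\C)CC/C=C(\C)CCC=C(C)C)C(=O)Oc2ccccc2C1=O | intermediate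
10 | dec-2-yn-1-ol | CCCCCCCC#CCO | starting material
11 | (2Z)-dec-2-en-1-ol | CCCCCCC/C=C\CO | intermediate
12 | (2Z)-dec-2-enal | CCCCCCC/C=C\C=O | intermediate
13 | methylzinc alkynide of 9, methyl{7-[(3S)-2,4-dioxo-3-farnesylchroman-3-yl]-5-oxohepta-1,3-diyn-1-yl}zinc (alkynylzinc, formed in the flask, not isolated) | C[Zn]C#CC#CC(=O)CC[C@@]1(C/C=C(\C)CC/C=C(\C)CCC=C(C)C)C(=O)Oc2ccccc2C1=O | intermediate
14 | (3S)-3-[(8S,9Z)-8-hydroxy-3-oxoheptadec-9-ene-4,6-diyn-1-yl]-3-[(2E,6E)-3,7,11-trimethyldodeca-2,6,10-trien-1-yl]chromane-2,4-dione (CNP0346147.1) | CCCCCCC/C=C\[C@H](O)C#CC#CC(=O)CC[C@@]1(C/C=C(\C)CC/C=C(\C)CCC=C(C)C)C(=O)Oc2ccccc2C1=O | target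

## Step count and risks

Total step count: 7. Longest linear sequence: 4 steps (steps 1, 3, 4, 7 or steps 2, 3, 4, 7).

The three steps most likely to fail:

**Step 3 (the proposed new Michael addition).** Face selection at C-3 is unproven, and O-attack of the coumarinolate on the ynone carbon could compete. The fallback uses known chemistry. It sets out from 3 and 7 and joins them by the ordinary amine-catalysed Michael addition (DABCO 10 mol %, CH2Cl2, 0 °C). This gives racemic material, that is 8 together with its mirror image (3R)-3-[3-oxo-7-(trimethylsilyl)hepta-4,6-diyn-1-yl]-3-[(2E,6E)-3,7,11-trimethyldodeca-2,6,10-trien-1-yl]chromane-2,4-dione F1. The two are separated by preparative supercritical-fluid chromatography on an amylose tris(3,5-dimethylphenylcarbamate) phase, and the route is rejoined at 8.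

**Step 7.** The donor 9 carries an aryl lactone and two ketones and must survive two equivalents of Me2Zn, and the (Z)-enal can isomerise. The fallback turns the order round, so that the zinc chemistry is done on a small donor and the Michael addition comes last. It sets out from 6 (taken from step 2 after the aqueous wash, before Et3N), from 12 and from 3.
- Bu4NF/AcOH in THF at −78 °C converts 6 into 1-chlorohepta-4,6-diyn-3-one F2.
- Me2Zn with (S,S)-ProPhenol turns F2 into its methylzinc alkynide, (7-chloro-5-oxohepta-1,3-diyn-1-yl)(methyl)zinc F3, which adds to 12 to give (8S,9Z)-1-chloro-8-hydroxyheptadec-9-ene-4,6-diyn-3-one F4.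
- Et3N (1.05 equiv, −20 °C, filtration through silica) eliminates HCl to give (8S,9Z)-8-hydroxyheptadeca-1,9-diene-4,6-diyn-3-one F5.
- Cat-Q-catalysed Michael addition of 3 to F5 under the conditions of step 3 gives 14, where the fallback comes back to the route.

**Step 2.** The enone 7 is a cross-conjugated ketone that polymerises easily, and the AlCl3 acylation of the diyne with a β-chloro acyl chloride may be low-yielding. The fallback makes the same C–C bond by nucleophilic instead of electrophilic means. It sets out from 4.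
- MeLi·LiBr (1.0 equiv, THF, −78 to 20 °C) removes one silyl group to give lithium 4-(trimethylsilyl)buta-1,3-diyn-1-ide F6.
- Addition of F6 to acrolein at −78 °C gives racemic 7-(trimethylsilyl)hept-1-ene-4,6-diyn-3-ol F7.
- MnO2 in CH2Cl2 at 0 °C oxidises F7 to 7, where the fallback comes back to the route.

## Further compounds

F1 | step 3 | (3R)-3-[3-oxo-7-(trimethylsilyl)hepta-4,6-diyn-1-yl]-3-[(2E,6E)-3,7,11-trimethyldodeca-2,6,10-trien-1-yl]chromane-2,4-dione | C[Si](C)(C)C#CC#CC(=O)CC[C@]1(C/C=C(\C)CC/C=C(\C)CCC=C(C)C)C(=O)Oc2ccccc2C1=O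
F2 | step 7 | 1-chlorohepta-4,6-diyn-3-one | ClCCC(=O)C#CC#C
F3 | step 7 | (7-chloro-5-oxohepta-1,3-diyn-1-yl)(methyl)zinc | C[Zn]C#CC#CC(=O)CCCl
F4 | step 7 | (8S,9Z)-1-chloro-8-hydroxyheptadec-9-ene-4,6-diyn-3-one | CCCCCCC/C=C\[C@H](O)C#CC#CC(=O)CCCl
F5 | step 7 | (8S,9Z)-8-hydroxyheptadeca-1,9-diene-4,6-diyn-3-one | CCCCCCC/C=C\[C@H](O)C#CC#CC(=O)C=C
F6 | step 2 | lithium 4-(trimethylsilyl)buta-1,3-diyn-1-ide | [Li]C#CC#C[Si](C)(C)C
F7 | step 2 | 7-(trimethylsilyl)hept-1-ene-4,6-diyn-3-ol (racemic) | C=CC(O)C#CC#C[Si](C)(C)C
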